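The constants we start from are two rate constants read from the grey run, and their ratio is the quantity we carry to the new flasks.

common to all: starting material 0.050 M

|  | second substrate | free catalyst | remark | time |
|---|---|---|---|---|
| green | 0.025 M | 0.28 mM | run made earlier |  |
| grey | 0.025 M | 1.1 mM | run made earlier |  |
| blue | 0.025 M | 3 mM | run made earlier |  |
| east | 0.0250 M | 0.80 mM |  | 15 min |
| north-east | 0.0250 M | 2.0 mM |  | 15 min |
| north-west | 0.0250 M | 0.30 mM |  | 15 min |
| west | 0.0250 M | 4.0 mM |  | 15 min |
| north | 0.0250 M | 0.60 mM |  | 15 min |
| south-west | 0.0250 M | 1.2 mM |  | 15 min |

| run | time / min | target / % | uncatalysed product / % |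
|---|---|---|---|
| green | 1.50 | 6 | 2 |
| green | 3.00 | 7 | 7 |
| green | 5.00 | 9 | 14 |
| green | 6.00 | 13 | 13 |
| green | 8.00 | 19 | 15 |
| grey | 0.667 | 8 | 0 |
| grey | 2.00 | 18 | 4 |
| grey | 4.00 | 28 | 7 |
| grey | 5.00 | 42 | 10 |
| grey | 8.00 | 54 | 13 |
| blue | 0.667 | 15 | 7 |
| blue | 1.00 | 24 | 0 |
| blue | 2.00 | 43 | 2 |
| blue | 4.00 | 66 | 5 |
| blue | 8.00 | 87 | 3 |

(readings scatter by 2 percentage points)

- the earlier runs were read with a standard deviation of 2 percentage points

- the flasks put in order of share of target in all that became target or uncatalysed product, best first, at 15 min (east / north-east / north-west / west / north / south-west)
- the share of target in all that became target or uncatalysed product of the flask you put first, at 15 min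
- the share of target in all that became target or uncatalysed product of the flask you put last, at 15 min

Take the main step first, starting material to target over the catalyst. With this step in the flask, the share is 100 per cent whatever the catalyst charge, and we write the speed as a pseudo-first-order constant that goes with c(free catalyst). At the last grey reading, 54% target and 13% uncatalysed product, taken as a first-order loss of starting material, give a total constant of 0.139 /min.

Now add the uncatalysed step. Splitting the total in proportion to the two grey readings gives 0.112 /min for target and 0.0269 /min for uncatalysed product. Both routes draw on the same starting material, so if each is first order in it, their ratio should hold over time, and the grey readings show 4.00 and later 4.15. Taking the catalysed constant in proportion to the charge, we define c*, the charge of free catalyst at which both routes run equally fast: 0.265 mM. The share is then c(free catalyst)/(c(free catalyst) + c*).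

Last comes the second substrate, and here we add no term, so the number stays as it is: the last blue reading of target amounts to 0.0435 M, more than the 0.025 M of second substrate charged, so target is not made mole for mole from it. The green run, with the lowest charge, reads c* as 0.221 mM, but its small readings carry a scatter of 2 points, so we keep the grey value.

The share rises with the charge, so we expect west, at 4.0 mM, first at 93.8%. North-west, at 0.30 mM, comes last at 53.1%.

The forecast gives west > north-east > south-west > east > north > north-west, with 94.5% for west and 60% for north-west. Its low value differs from ours, since it holds that “substrate depletion by 15 min lifts this to about 60%”.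

The flasks give west > north-east > south-west > east > north > north-west, with 94.1% for west and 52.9% for north-west.

    starting material + free catalyst ⇌ catalyst intermediate A (K = 73.0 /M, k = 2.40 /M/s)
    catalyst intermediate A → free catalyst + target (k = 1.30 /s)
    second substrate + free catalyst ⇌ catalyst intermediate B (K = 38.0 /M, k = 2.70 /M/s)
    catalyst intermediate B → free catalyst + second product (k = 0.0630 /s)
    starting material → uncatalysed product (k = 4.40 × 10⁻⁴ /s)
    second substrate ⇌ dormant form (K = 3.20, k = 6.60 × 10⁻⁴ /s)

With c* at 0.265 mM, our share for north-west was 53.1%, and the flask stands at 52.9%. Left until 150 min, north-west reads 55.0%. A neighbour flask, the same as west but with 1.00 mM of free catalyst, gets 79.1% from c*, and that flask stands at 79.5%.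

The numbers in the tables stem from a simulated flask on assumed constants, and the scatter is random.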